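## Retrosynthetic overview

1. The last bond made is C4 of the flavan unit to C6 of the flavanone unit. The electrophile is the flavan-4-yl cation / para-quinone methide, generated by protonating a racemic flav-3-ene with a chiral Brønsted acid that passes only the (2S)-enantiomer on to product (kinetic resolution). The nucleophile is (R)-pinostrobin.
2. The flav-3-ene is cut at O1–C2 and C4–C4a into 2,5-dimethoxyresorcinol and cinnamaldehyde, joined through a vinylogous ortho-quinone methide that closes by oxa-6π electrocyclisation (flavan ring C).
3. (R)-Pinostrobin comes from a Claisen–Schmidt chalcone, oxa-Michael closure of flavanone ring C (the chalcone isomerase reaction), then kinetic resolution.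
4. 2,5-Dimethoxyresorcinol comes from 4-methoxyphenol by ortho-dibromination/O-methylation and double hydroxylation.
5. Ring order: flavanone ring C and flavan ring C are each closed by attack of a phenol oxygen on the cinnamoyl-derived C3 unit; the two halves are joined last.

Assumption: the SMILES descriptors are taken literally, i.e. flavanone C2 = R, flavan C2 = S and C4 = S (2-phenyl and 4-aryl trans), with the flavan attached at C6 of the flavanone.

## Route

Step 1
Reactants: 1 4-methoxyphenol
Product: 3 1,3-dibromo-2,5-dimethoxybenzene, via 2,6-dibromo-4-methoxyphenol 2 (not isolated)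
Conditions: Br2 (2.05 equiv), MeCN, 0 °C to rt; then K2CO3 (5 equiv), MeI (2 equiv), 50 °C
Reagents that add atoms: bromine, BrBr; iodomethane, CI
Why: Electrophilic aromatic bromination goes to both positions ortho to the free OH (the stronger director, para position blocked by OMe), and the acidic 2,6-dibromophenol is then O-methylated in the same flask (Williamson ether synthesis); no stereocentre is formed.

Step 2
Reactants: 3 1,3-dibromo-2,5-dimethoxybenzene
Product: 4 2,5-dimethoxyresorcinol (2,5-dimethoxybenzene-1,3-diol)
Conditions: Pd2(dba)3 (2 mol%), t-BuXPhos (8 mol%), KOH (6 equiv), 1,4-dioxane/H2O 1:1, 100 °C, argon; acidic work-up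
Reagents that add atoms: potassium hydroxide, [K+].[OH-]
Why: Palladium-catalysed C–O cross-coupling of an aryl bromide with hydroxide (Buchwald-type hydroxylation), in which the bulky biaryl phosphine enforces C–O reductive elimination; the two C–Br bonds are equivalent and no stereocentre is formed.

Step 3
Reactants: 4 2,5-dimethoxyresorcinol (1.3 equiv); 5 (E)-cinnamaldehyde
Product: 7 racemic 7-hydroxy-5,8-dimethoxy-2-phenyl-2H-chromene (flav-3-ene), via vinyl ortho-quinone methide 6 (not isolated)
Conditions: PhB(OH)2 (1.0 equiv), EtCO2H (0.3 equiv), toluene, reflux, Dean–Stark; quick filtration through Et3N-deactivated silica, used at once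
Reagents that add atoms: none
Why: Phenylboronic acid-templated ortho-specific 1,2-addition of the phenol to the aldehyde (Nagata-type chromene synthesis), loss of water to the vinylogous ortho-quinone methide 6 and oxa-6π electrocyclisation close ring C of the flavan unit through the same phenol-O to C2 bond as the chalcone-to-flavanone cyclisation; 4 is symmetric so only one regioisomer can form, and C2 is formed racemic (selected in step 6).

Step 4
Reactants: 8 2',6'-dihydroxy-4'-methoxyacetophenone; 9 benzaldehyde
Product: 11 racemic pinostrobin (5-hydroxy-7-methoxy-2-phenylchroman-4-one), via pinostrobin chalcone 10 (not isolated)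
Conditions: KOH (50% aq), EtOH, rt, 48 h; then AcOH to pH 5, NaOAc, reflux
Reagents that add atoms: none
Why: Claisen–Schmidt aldol condensation gives the 2',6'-dihydroxychalcone 10, which closes ring C by intramolecular 6-endo oxa-Michael addition (the chalcone isomerase reaction run without enzyme); both OH groups give the same flavanone by symmetry, and C2 is formed racemic (resolved in step 5).

Step 5
Reactants: 11 racemic pinostrobin
Product: 12 (R)-pinostrobin ((2R)-5-hydroxy-7-methoxy-2-phenylchroman-4-one)
Conditions: RuCl(p-cymene)[(S,S)-TsDPEN] (1 mol%), HCO2H/Et3N 5:2, EtOAc, 25 °C, stopped at ca. 55% conversion (chiral HPLC); chromatography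
Reagents that add atoms: none
Why: Noyori–Ikariya asymmetric transfer hydrogenation run as a kinetic resolution: the (S,S)-catalyst delivers hydride to give (4S)-alcohols, which is matched only for the (2S)-flavanone (forming the 2,4-cis flavan-4-ol), so the (2S)-enantiomer is consumed and (2R)-12 is recovered in high ee with no bond of 12 changed.

Step 6
Reactants: 7 racemic 7-hydroxy-5,8-dimethoxy-2-phenyl-2H-chromene (1 equiv, added by syringe pump over 8 h); 12 (R)-pinostrobin (3 equiv, excess recovered)
Product: 14 (2R)-5-hydroxy-6-[(2S,4S)-7-hydroxy-5,8-dimethoxy-2-phenylchroman-4-yl]-7-methoxy-2-phenylchroman-4-one (target), via (S)-para-quinone methide 13 (not isolated)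
Conditions: 3,3'-bis(2,4,6-triisopropylphenyl)-1,1'-binaphthyl-2,2'-diyl N-triflylphosphoramide (10 mol%, the antipode that gives 14), 4 Å MS, CH2Cl2, −40 °C, stopped at ca. 50% conversion of 7 (chiral HPLC), Et3N quench; chromatography separates 14 from unreacted (R)-7 and excess 12
Reagents that add atoms: none
Why: Proposed new method: a kinetic resolution in which the chiral acid reversibly protonates C3 of the 4-hydroxystyrene-type flavene to the hydrogen-bonded flavan-4-yl cation / para-quinone methide 13, the only free OH of 12 (5-OH, ortho-directing to C6) docks on the phosphoryl oxygen, and C6 attacks C4 axially on the face anti to the pseudo-equatorial 2-phenyl group (2,4-trans, i.e. 4S from 2S); this substrate-preferred face coincides with the face left open by the catalyst only in the ion pair of the (2S)-cation, so the mismatched (2R)-cation loses its proton again and (R)-7 is left unreacted (at most 50% of 7 can reach 14); the closest known reactions are chiral phosphoric acid-catalysed Friedel–Crafts 1,6-additions of phenols to quinone methides generated from hydroxystyrenes and the acid-mediated 4-arylation of flav-3-enes and flavan-4-ols, which gives 2,4-trans-4-arylflavans.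

## Compound list

1 | 4-methoxyphenol | COc1ccc(O)cc1 | starting material
2 | 2,6-dibromo-4-methoxyphenol | COc1cc(Br)c(O)c(Br)c1 | intermediate
3 | 1,3-dibromo-2,5-dimethoxybenzene | COc1cc(Br)c(OC)c(Br)c1 | intermediate
4 | 2,5-dimethoxyresorcinol | COc1cc(O)c(OC)c(O)c1 | intermediate
5 | (E)-cinnamaldehyde | O=C/C=C/c1ccccc1 | starting material
6 | vinyl ortho-quinone methide: 3-hydroxy-2,5-dimethoxy-6-[(E)-3-phenylprop-2-enylidene]cyclohexa-2,4-dien-1-one, styryl group syn to C=O | O=C1C(OC)=C(O)C=C(OC)/C1=C/C=C/c1ccccc1 | intermediate
7 | racemic 7-hydroxy-5,8-dimethoxy-2-phenyl-2H-chromene | COc1cc(O)c(OC)c2OC(c3ccccc3)C=Cc12 | intermediate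
8 | 2',6'-dihydroxy-4'-methoxyacetophenone | CC(=O)c1c(O)cc(OC)cc1O | starting material
9 | benzaldehyde | O=Cc1ccccc1 | starting material
10 | pinostrobin chalcone ((E)-2',6'-dihydroxy-4'-methoxychalcone) | COc1cc(O)c(C(=O)/C=C/c2ccccc2)c(O)c1 | intermediate
11 | racemic pinostrobin | COc1cc(O)c2C(=O)CC(c3ccccc3)Oc2c1 | intermediate
12 | (R)-pinostrobin | COc1cc(O)c2C(=O)C[C@H](c3ccccc3)Oc2c1 | intermediate
13 | (S)-para-quinone methide: (2S)-5,8-dimethoxy-2-phenyl-2,3-dihydro-7H-chromen-7-one | COC1=CC(=O)C(OC)=C2O[C@H](c3ccccc3)CC=C12 | intermediate
14 | (2R)-5-hydroxy-6-[(2S,4S)-7-hydroxy-5,8-dimethoxy-2-phenylchroman-4-yl]-7-methoxy-2-phenylchroman-4-one | COc1cc2c(c(O)c1[C@@H]1C[C@@H](c3ccccc3)Oc3c(OC)c(O)cc(OC)c31)C(=O)C[C@H](c1ccccc1)O2 | target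

## Step count and risks

Total steps: 6. Longest linear sequence: 4 steps (steps 1, 2, 3 and 6, from 4-methoxyphenol); steps 4 and 5 form the second branch.

**Step 6 (most likely to fail).** The selectivity of the chiral acid between the two enantiomers of 7 is unproven, and the sense of induction must be found by experiment. If the acid differentiates poorly, (R)-7 also reacts under substrate control and the (2R,4R)-flavan diastereomer of 14 has to be separated. Ring A of 7 and of 14 has a free, electron-rich C6 position, and unreacted (R)-7 accumulates, so self-condensation competes; hence the slow addition, the low temperature, the excess of 12 and the stop at half conversion. Attack at C8 of 12 instead of C6 is also possible.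

The fallback sets out from 4 and comes back to the route at 14. Compound 4 is acylated with cinnamoyl chloride and BF3·OEt2 and the ring is closed with NaOAc in refluxing EtOH to give racemic 7-hydroxy-5,8-dimethoxyflavanone F1. Transfer hydrogenation with RuCl(p-cymene)[(S,S)-TsDPEN] and HCO2H/Et3N reduces only the (2S)-enantiomer, giving (2S,4S)-7-hydroxy-5,8-dimethoxyflavan-4-ol F2, which is separated from the unreduced ketone. F2 is then ionised with BF3·OEt2 in CH2Cl2 at −40 °C in the presence of 12 (3 equiv); the same cation is trapped anti to the 2-phenyl group to give 14 with flavan C2 already fixed.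

**Step 3.** The free-phenol, electron-rich flavene may dimerise or oxidise under hot acidic conditions, and a second chromene ring could form on the remaining OH.

The fallback sets out from 4 and comes back at 7. Compound 4 (in excess) is C-alkylated with (E)-cinnamyl alcohol in warm aqueous formic acid (Friedel–Crafts allylation at the only free ring position) to give 4-[(E)-cinnamyl]-2,5-dimethoxyresorcinol F3. DDQ (1.0 equiv, benzene, rt) then abstracts the doubly activated benzylic hydride to form quinone methide 6, which closes to 7 under neutral conditions.

**Step 2.** Double hydroxylation of an electron-rich dibromide may stall after the first C–O bond, and the product is air-sensitive in hot base.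

The fallback sets out from 3 and comes back at 4. Compound 3 is borylated with B2pin2, PdCl2(dppf) and KOAc in dioxane at 90 °C to give 2,2'-(2,5-dimethoxy-1,3-phenylene)bis(4,4,5,5-tetramethyl-1,3,2-dioxaborolane) F4. Oxidation with H2O2 and NaOH in THF at 0 °C then gives 4 under mild conditions.

## Further compounds

F1 | step 6 | racemic 7-hydroxy-5,8-dimethoxyflavanone | COc1cc(O)c(OC)c2OC(c3ccccc3)CC(=O)c12
F2 | step 6 | (2S,4S)-7-hydroxy-5,8-dimethoxyflavan-4-ol | COc1cc(O)c(OC)c2O[C@H](c3ccccc3)C[C@H](O)c12
F3 | step 3 | 4-[(E)-cinnamyl]-2,5-dimethoxyresorcinol | COc1cc(O)c(OC)c(O)c1C/C=C/c1ccccc1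
F4 | step 2 | 2,2'-(2,5-dimethoxy-1,3-phenylene)bis(4,4,5,5-tetramethyl-1,3,2-dioxaborolane) | COc1cc(B2OC(C)(C)C(C)(C)O2)c(OC)c(B2OC(C)(C)C(C)(C)O2)c1
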